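The decalin is disconnected in ring A across C3–C4 and C5–C10 (eudesmane numbering), which unravels it into an acyclic (E,E,E)-triene. An intramolecular Diels–Alder reaction of a 1-benzyloxy-4-methyl diene (C3=C2–C1=C10) with an α-methyl enone (C4=C5, acetyl on C4), tethered through C6–C9, closes rings A and B at once and sets C3, C4, C5 and C10. It exploits the vicinal C3–O/C4–O pair beside the trans C5–C10 fusion: the C3 oxygen is the diene donor, the C4 acetoxy group is a latent acetyl (Baeyer–Villiger), and a silyloxy stereocentre at C8 (later the ketone) fixes the absolute sense.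

Key step: step 7

Remark (assumptions): eudesmane numbering is used for all ring compounds (ring A = C1–C5 and C10, ring B = C5–C10; α = the face opposite the C10 methyl). Aldol 23 is drawn as its 7β-substituted epimer; either C7 epimer converges in step 13. Compounds 1, 2, 7, 9, 11, 15 and 21 are taken as commercial.

Step 1
Reactants: 1 (R)-1,2-epoxy-5-hexene; 2 lithium acetylide–ethylenediamine complex
Product: 3 (R)-oct-7-en-1-yn-4-ol
Conditions: HC≡CLi·H2NCH2CH2NH2, DMSO, 0 °C to rt; aqueous work-up
Reagents that add atoms: none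
Why: Epoxide ring opening by SN2 attack of the acetylide at the unsubstituted carbon leaves the carbinol stereocentre (the future C8) unchanged from 1.

Step 2
Reactants: 3 (R)-oct-7-en-1-yn-4-ol
Product: 4 (R)-triethyl(oct-7-en-1-yn-4-yloxy)silane
Conditions: Et3SiCl, imidazole, CH2Cl2, 0 °C to rt
Reagents that add atoms: chlorotriethylsilane, CC[Si](Cl)(CC)CC
Why: Standard silylation of a secondary alcohol; the triethylsilyl ether later steers the cycloaddition and masks the C8 ketone.

Step 3
Reactants: 4 (R)-triethyl(oct-7-en-1-yn-4-yloxy)silane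
Product: 6 (1E,4R)-triethyl[(1-iodo-2-methylocta-1,7-dien-4-yl)oxy]silane, via alkenylalane 5 (not isolated)
Conditions: Me3Al (2.5 equiv), Cp2ZrCl2 (0.25 equiv), CH2Cl2, 0 °C to rt; then I2, THF, −30 to 0 °C
Reagents that add atoms: trimethylaluminium, C[Al](C)C; iodine, II
Why: Zirconium-catalysed carboalumination of the terminal alkyne (Negishi methylalumination) adds CH3 and Al syn with methyl on the internal carbon, and iodinolysis with retention gives the E iodide (chain trans, methyl cis to iodine); the monosubstituted alkene is inert under these conditions.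

Step 4
Reactants: 6 (1E,4R)-triethyl[(1-iodo-2-methylocta-1,7-dien-4-yl)oxy]silane; 7 3-methylbut-3-en-2-one
Product: 8 (3E,7R,9E)-10-iodo-3,9-dimethyl-7-(triethylsilyloxy)deca-3,9-dien-2-one
Conditions: second-generation Hoveyda–Grubbs catalyst RuCl2(H2IMes)(=CH-C6H4-2-O-i-Pr) (5 mol %), 7 (10 equiv), CH2Cl2, 40 °C
Reagents that add atoms: none
Why: Olefin cross-metathesis of a terminal alkene with a 1,1-disubstituted α-methyl enone, driven by loss of ethylene, should give the thermodynamically preferred E trisubstituted enone; the trisubstituted iodoalkene does not engage the carbene.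

Step 5
Reactants: 8 (3E,7R,9E)-10-iodo-3,9-dimethyl-7-(triethylsilyloxy)deca-3,9-dien-2-one; 9 vinylboronic acid pinacol ester
Product: 10 (3E,7R,9E,11E)-3,9-dimethyl-12-(4,4,5,5-tetramethyl-1,3,2-dioxaborolan-2-yl)-7-(triethylsilyloxy)dodeca-3,9,11-trien-2-one
Conditions: Pd(OAc)2 (5 mol %), P(o-tol)3 (12 mol %), AgOAc (1.2 equiv), MeCN, 50 °C
Reagents that add atoms: none
Why: Heck–Mizoroki vinylation of the alkenyl iodide with the vinylboronate under base-free silver conditions (which suppress Suzuki transmetalation) should give the E dienylboronate by syn insertion and syn β-hydride elimination, with the iodide geometry retained.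

Step 6
Reactants: 10 (3E,7R,9E,11E)-3,9-dimethyl-12-(4,4,5,5-tetramethyl-1,3,2-dioxaborolan-2-yl)-7-(triethylsilyloxy)dodeca-3,9,11-trien-2-one; 11 benzyl alcohol
Product: 12 (3E,7R,9E,11E)-12-benzyloxy-3,9-dimethyl-7-(triethylsilyloxy)dodeca-3,9,11-trien-2-one
Conditions: Cu(OAc)2 (2 equiv), Et3N (4 equiv), BnOH/CH2Cl2 (1:1), 4 Å MS, rt
Reagents that add atoms: none
Why: Copper-promoted oxidative C–O coupling of an alkenyl pinacol boronate with an alcohol (Chan–Lam–Evans type) should replace boron by benzyloxy with retention of the E geometry, giving the donor diene.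

Step 7
Reactants: 12 (3E,7R,9E,11E)-12-benzyloxy-3,9-dimethyl-7-(triethylsilyloxy)dodeca-3,9,11-trien-2-one
Product: 13 4α-acetyl-3α-benzyloxy-8α-triethylsilyloxy-11,12,13-trinor-5αH-eudesm-1-ene (trans-fused, 10β-methyl, 4β-methyl)
Conditions: PhMe (0.01 M), BHT (0.1 equiv), i-Pr2NEt (0.1 equiv), sealed tube, 140 °C
Reagents that add atoms: none
Why: Thermal, concerted but asynchronous [4+2] cycloaddition of normal electron demand (closest known type: the intramolecular Diels–Alder reaction of a 1,3,9-decatriene with a terminally activated E dienophile), in which the benzyloxy group on C3 raises the diene HOMO and makes C10 the nucleophilic terminus, matched with the enone β-carbon C5, so that C5–C10 forms ahead of C3–C4. Ring A closes as the new cyclohexene of the cycloaddition (both new bonds), and ring B closes through the C5–C10 bond alone, with the four-carbon tether C6–C9 in a chair-like arrangement. C10 and C3 follow from the diene geometry (methyl inside, tether and benzyloxy outside, suprafacial addition) and C4 and C5 from the E enone (acetyl cis to H5), while the endo orientation of the acetyl group with the tether anti places 3-O, 4-acetyl and H5 on the α face and both methyls on the β face, which is the trans ring fusion. The absolute sense is relayed from C8: its triethylsilyloxy group takes the equatorial site of the chair-like tether, because the axial site would clash 1,3-diaxially with the inside methyl on C10, so only one diene face is used. The step needs endo (trans-fused) over exo (cis-fused) selectivity and π-facial selectivity, secured by the carbonyl-endo preference of the enone and by the C8 substituent; no other ring size is accessible to diene and enone, so periselectivity is not in question.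

Step 8
Reactants: 13 4α-acetyl-3α-benzyloxy-8α-triethylsilyloxy-11,12,13-trinor-5αH-eudesm-1-ene
Product: 14 4α-acetyl-3α-hydroxy-8α-triethylsilyloxy-11,12,13-trinor-5αH-eudesmane
Conditions: H2 (1 atm), Pd/C (10 wt % palladium on carbon), EtOAc, rt
Reagents that add atoms: none
Why: Heterogeneous hydrogenation saturates the cis-disubstituted C1=C2 bond and hydrogenolysis cleaves the benzyl ether in the same operation; no stereocentre is created and the silyl ether and ketone are untouched in ethyl acetate.

Step 9
Reactants: 14 4α-acetyl-3α-hydroxy-8α-triethylsilyloxy-11,12,13-trinor-5αH-eudesmane; 15 angelic acid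
Product: 17 4α-acetyl-3α-angeloyloxy-8α-triethylsilyloxy-11,12,13-trinor-5αH-eudesmane, via mixed anhydride 16 (not isolated)
Conditions: 15, 2,4,6-Cl3C6H2COCl, Et3N, PhMe, rt; then 14, PhMe, 80 °C
Reagents that add atoms: none
Why: Yamaguchi-type esterification through the mixed 2,4,6-trichlorobenzoic anhydride acylates the hindered axial C3 alcohol at the less hindered angeloyl carbonyl without a nucleophilic catalyst, conditions chosen to avoid Z-to-E isomerisation; C3 keeps its configuration.

Step 10
Reactants: 17 4α-acetyl-3α-angeloyloxy-8α-triethylsilyloxy-11,12,13-trinor-5αH-eudesmane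
Product: 18 4α-acetoxy-3α-angeloyloxy-8α-triethylsilyloxy-11,12,13-trinor-5αH-eudesmane
Conditions: mCPBA (3 equiv), NaHCO3, CH2Cl2, 0 °C to rt
Reagents that add atoms: 3-chloroperbenzoic acid, OOC(=O)c1cccc(Cl)c1
Why: Baeyer–Villiger oxidation of the methyl ketone, with migration of the tertiary C4 (far better than methyl) and retention of configuration, turns 4α-acetyl into 4α-acetoxy; the electron-poor angelate alkene should not be epoxidised by the buffered peracid.

Step 11
Reactants: 18 4α-acetoxy-3α-angeloyloxy-8α-triethylsilyloxy-11,12,13-trinor-5αH-eudesmane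
Product: 20 4α-acetoxy-3α-angeloyloxy-11,12,13-trinor-5αH-eudesman-8-one, via C8 alcohol 19 (not isolated)
Conditions: CrO3, H2SO4, H2O (Jones reagent), acetone, 0 °C
Reagents that add atoms: none
Why: Jones oxidation in which the aqueous acid first hydrolyses the secondary triethylsilyl ether and chromic acid then oxidises the liberated C8 alcohol to the ketone; the esters and the conjugated alkene are inert.

Step 12
Reactants: 20 4α-acetoxy-3α-angeloyloxy-11,12,13-trinor-5αH-eudesman-8-one; 21 acetone
Product: 23 4α-acetoxy-3α-angeloyloxy-11-hydroxy-5αH,7αH-eudesman-8-one, via lithium enolate 22 (not isolated)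
Conditions: LiN(SiMe3)2 (1.05 equiv), THF, −78 °C; acetone (5 equiv), −78 °C; AcOH quench
Reagents that add atoms: none
Why: Directed aldol addition: the amide base removes the more accessible C7 proton (C9 is neopentyl beside quaternary C10, and the ketone is far more acidic than the two esters at −78 °C) and the lithium enolate adds to acetone; the C7 configuration is irrelevant because step 13 removes it.

Step 13
Reactants: 23 4α-acetoxy-3α-angeloyloxy-11-hydroxy-5αH,7αH-eudesman-8-one
Product: 25 4α-acetoxy-3α-angeloyloxy-5αH-eudesm-7(11)-en-8-one, via tertiary mesylate 24 (not isolated)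
Conditions: MsCl, Et3N (5 equiv), CH2Cl2, 0 °C to rt
Reagents that add atoms: none
Why: Mesylation of the tertiary aldol hydroxyl (through sulfene) followed by E1cB elimination through the C8 enolate should give the conjugated isopropylidene ketone regioselectively.

Step 14
Reactants: 25 4α-acetoxy-3α-angeloyloxy-5αH-eudesm-7(11)-en-8-one
Product: 26 3α-angeloyloxy-4α-acetoxy-7α-hydroperoxy-5αH-eudesm-11(12)-en-8-one (CNP0360871.1)
Conditions: O2, tetraphenylporphyrin (1 mol %), visible light, CH2Cl2, −20 °C
Reagents that add atoms: dioxygen, O=O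
Why: Schenck ene reaction of singlet oxygen with the s-cis-locked tetrasubstituted enone: oxygen bonds to C7 from the α face (axial approach, anti to the C10 methyl) while a hydrogen of the C11 methyl syn to the carbonyl shifts, creating the 7α-hydroperoxide and the 11(12) alkene; the trisubstituted electron-poor angelate should react far more slowly.

Compound list
1 | (R)-1,2-epoxy-5-hexene [(2R)-2-(but-3-enyl)oxirane] | C=CCC[C@@H]1CO1 | starting material
2 | lithium acetylide–ethylenediamine complex | [Li]C#C.NCCN | starting material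
3 | (R)-oct-7-en-1-yn-4-ol | C#CC[C@H](O)CCC=C | intermediate
4 | (R)-triethyl(oct-7-en-1-yn-4-yloxy)silane | C#CC[C@H](O[Si](CC)(CC)CC)CCC=C | intermediate
5 | dimethyl[(1E,4R)-2-methyl-4-(triethylsilyloxy)octa-1,7-dien-1-yl]alane | C[Al](C)/C=C(\C)C[C@H](O[Si](CC)(CC)CC)CCC=C | intermediate
6 | (1E,4R)-triethyl[(1-iodo-2-methylocta-1,7-dien-4-yl)oxy]silane | I/C=C(\C)C[C@H](O[Si](CC)(CC)CC)CCC=C | intermediate
7 | 3-methylbut-3-en-2-one | CC(=O)C(C)=C | starting material
8 | (3E,7R,9E)-10-iodo-3,9-dimethyl-7-(triethylsilyloxy)deca-3,9-dien-2-one | CC(=O)/C(C)=C/CC[C@@H](O[Si](CC)(CC)CC)C/C(C)=C/I | intermediate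
9 | vinylboronic acid pinacol ester (4,4,5,5-tetramethyl-2-vinyl-1,3,2-dioxaborolane) | C=CB1OC(C)(C)C(C)(C)O1 | starting material
10 | (3E,7R,9E,11E)-3,9-dimethyl-12-(4,4,5,5-tetramethyl-1,3,2-dioxaborolan-2-yl)-7-(triethylsilyloxy)dodeca-3,9,11-trien-2-one | CC(=O)/C(C)=C/CC[C@@H](O[Si](CC)(CC)CC)C/C(C)=C/C=C/B1OC(C)(C)C(C)(C)O1 | intermediate
11 | benzyl alcohol | OCc1ccccc1 | starting material
12 | (3E,7R,9E,11E)-12-benzyloxy-3,9-dimethyl-7-(triethylsilyloxy)dodeca-3,9,11-trien-2-one | CC(=O)/C(C)=C/CC[C@@H](O[Si](CC)(CC)CC)C/C(C)=C/C=C/OCc1ccccc1 | intermediate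
13 | 4α-acetyl-3α-benzyloxy-8α-triethylsilyloxy-11,12,13-trinor-5αH-eudesm-1-ene | C1C[C@@H]2[C@](C)(C=C[C@@H](OCc3ccccc3)[C@@]2(C)C(C)=O)C[C@@H]1O[Si](CC)(CC)CC | intermediate
14 | 4α-acetyl-3α-hydroxy-8α-triethylsilyloxy-11,12,13-trinor-5αH-eudesmane | C1C[C@@H]2[C@](C)(CC[C@@H](O)[C@@]2(C)C(C)=O)C[C@@H]1O[Si](CC)(CC)CC | intermediate
15 | angelic acid [(Z)-2-methylbut-2-enoic acid] | C/C=C(/C)C(=O)O | starting material
16 | angelic 2,4,6-trichlorobenzoic anhydride | C/C=C(/C)C(=O)OC(=O)c1c(Cl)cc(Cl)cc1Cl | intermediate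
17 | 4α-acetyl-3α-angeloyloxy-8α-triethylsilyloxy-11,12,13-trinor-5αH-eudesmane | C1C[C@@H]2[C@](C)(CC[C@@H](OC(=O)/C(C)=C\C)[C@@]2(C)C(C)=O)C[C@@H]1O[Si](CC)(CC)CC | intermediate
18 | 4α-acetoxy-3α-angeloyloxy-8α-triethylsilyloxy-11,12,13-trinor-5αH-eudesmane | C1C[C@@H]2[C@](C)(CC[C@@H](OC(=O)/C(C)=C\C)[C@@]2(C)OC(C)=O)C[C@@H]1O[Si](CC)(CC)CC | intermediate
19 | 4α-acetoxy-3α-angeloyloxy-8α-hydroxy-11,12,13-trinor-5αH-eudesmane | C1C[C@@H]2[C@](C)(CC[C@@H](OC(=O)/C(C)=C\C)[C@@]2(C)OC(C)=O)C[C@@H]1O | intermediate
20 | 4α-acetoxy-3α-angeloyloxy-11,12,13-trinor-5αH-eudesman-8-one | C1C[C@@H]2[C@](C)(CC[C@@H](OC(=O)/C(C)=C\C)[C@@]2(C)OC(C)=O)CC1=O | intermediate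
21 | acetone | CC(C)=O | starting material
22 | lithium 7(8)-enolate of ketone 20 | [Li]OC1=CC[C@@H]2[C@](C)(CC[C@@H](OC(=O)/C(C)=C\C)[C@@]2(C)OC(C)=O)C1 | intermediate
23 | 4α-acetoxy-3α-angeloyloxy-11-hydroxy-5αH,7αH-eudesman-8-one | CC(C)(O)[C@H]1C[C@@H]2[C@](C)(CC[C@@H](OC(=O)/C(C)=C\C)[C@@]2(C)OC(C)=O)CC1=O | intermediate
24 | 11-methanesulfonate of aldol 23 | CC(C)(OS(C)(=O)=O)[C@H]1C[C@@H]2[C@](C)(CC[C@@H](OC(=O)/C(C)=C\C)[C@@]2(C)OC(C)=O)CC1=O | intermediate
25 | 4α-acetoxy-3α-angeloyloxy-5αH-eudesm-7(11)-en-8-one | CC(C)=C1C[C@@H]2[C@](C)(CC[C@@H](OC(=O)/C(C)=C\C)[C@@]2(C)OC(C)=O)CC1=O | intermediate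
26 | 3α-angeloyloxy-4α-acetoxy-7α-hydroperoxy-5αH-eudesm-11(12)-en-8-one (CNP0360871.1) | C=C(C)[C@@]1(OO)C[C@@H]2[C@](C)(CC[C@@H](OC(=O)/C(C)=C\C)[C@@]2(C)OC(C)=O)CC1=O | target

Total step count: 14. Longest linear sequence: 14 steps (1 to 26).

Steps most likely to fail

Step 7. Both new bonds join a fully substituted carbon to a tertiary one, so the cycloaddition may be sluggish. A 1,5-hydrogen shift of the Z-methyl diene or decomposition of the acid-labile benzyl dienyl ether may compete on prolonged heating, and endo/exo (trans/cis fusion) selectivity may be low. The fallback sets out from compound 10 and comes back at compound 14; it leaves out step 6. The dienylboronate 10 itself is cyclised under Lewis-acid activation of the enone (Me2AlCl, CH2Cl2, −78 to 0 °C), which a boron-substituted diene tolerates and which strengthens the carbonyl-endo preference, to give the 3α-boryl octalin allylic boronate F1. Oxidation of the C–B bond with retention (NaBO3·4H2O, THF/H2O, rt) gives the 3α-hydroxy octalin allylic alcohol F2. Hydrogenation of C1=C2 (H2, Pd/C, EtOAc) then gives compound 14.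

Step 9. Acylation of the axial C3 hydroxyl beside quaternary C4 may be slow. Under heating with base, Z-to-E isomerisation of the angeloyl unit (tiglate formation) or retro-aldol opening of the β-hydroxy ketone may take over. The fallback sets out from compound 14 and comes back at compound 17; it builds the Z alkene on the ester instead of transferring it. Compound 14 is esterified at room temperature with 2-[bis(2,2,2-trifluoroethoxy)phosphoryl]propanoic acid (DCC, DMAP, CH2Cl2) to give the C3 phosphonopropionate F3. A Still–Gennari olefination with acetaldehyde (KN(SiMe3)2, 18-crown-6, THF, −78 °C; the phosphonate is far more acidic than the methyl ketone) then forms the Z-trisubstituted ester, compound 17.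

Step 14. Hydrogen abstraction from C6 instead of the C11 methyl would give the regioisomeric 11-hydroperoxy-6-en-8-one, and attack from the β face would give the C7 epimer. The fallback sets out from compound 25 and comes back at compound 26; it fixes the site of oxygenation through a silyl enol ether. Soft enolisation of 25 (Me3SiOTf, Et3N, CH2Cl2, 0 °C) under equilibrating conditions gives the extended 8-silyloxy-7,11(12)-diene, TMS dienol ether F4. Its silyloxy group is the inside substituent of the diene, which disfavours the s-cis form and hence [4+2] addition. Singlet oxygen (O2, tetraphenylporphyrin, visible light, CH2Cl2, −78 °C) then reacts in a silatropic ene reaction at C7 from the α face to give the 7α-silylperoxy ketone F5. Methanolysis (MeOH, rt) releases the hydroperoxide 26.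

Further compounds
F1 | step 7 | 4α-acetyl-3α-(4,4,5,5-tetramethyl-1,3,2-dioxaborolan-2-yl)-8α-triethylsilyloxy-11,12,13-trinor-5αH-eudesm-1-ene | C1C[C@@H]2[C@](C)(C=C[C@@H](B3OC(C)(C)C(C)(C)O3)[C@@]2(C)C(C)=O)C[C@@H]1O[Si](CC)(CC)CC
F2 | step 7 | 4α-acetyl-3α-hydroxy-8α-triethylsilyloxy-11,12,13-trinor-5αH-eudesm-1-ene | C1C[C@@H]2[C@](C)(C=C[C@@H](O)[C@@]2(C)C(C)=O)C[C@@H]1O[Si](CC)(CC)CC
F3 | step 9 | 4α-acetyl-3α-{2-[bis(2,2,2-trifluoroethoxy)phosphoryl]propanoyloxy}-8α-triethylsilyloxy-11,12,13-trinor-5αH-eudesmane (both epimers at the phosphonate-bearing carbon) | C1C[C@@H]2[C@](C)(CC[C@@H](OC(=O)C(C)P(=O)(OCC(F)(F)F)OCC(F)(F)F)[C@@]2(C)C(C)=O)C[C@@H]1O[Si](CC)(CC)CC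
F4 | step 14 | 4α-acetoxy-3α-angeloyloxy-8-trimethylsilyloxy-5αH-eudesma-7,11(12)-diene | C[Si](C)(C)OC1=C(C(C)=C)C[C@@H]2[C@](C)(CC[C@@H](OC(=O)/C(C)=C\C)[C@@]2(C)OC(C)=O)C1
F5 | step 14 | 4α-acetoxy-3α-angeloyloxy-7α-(trimethylsilylperoxy)-5αH-eudesm-11(12)-en-8-one | C=C(C)[C@@]1(OO[Si](C)(C)C)C[C@@H]2[C@](C)(CC[C@@H](OC(=O)/C(C)=C\C)[C@@]2(C)OC(C)=O)CC1=O
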